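How long is a chain in this flask at 2.5 min, and how much free monomer has reacted by then? I follow one unit of free monomer through its forks.

| flask | free monomer | initiator | remark | time |
|---|---|---|---|---|
| summer | 0.20 M | 0.80 mM | the very flask that is asked about, followed so far |  |
| flask | 0.20 M | 0.80 mM |  | 2.5 min |

- summer (time / s: monomer in chains / %, free monomer / %): 10.0: 11.3, 88.8; 12.0: 13.4, 86.1; 20.0: 20.0, 79.3; 25.0: 23.2, 76.1; 30.0: 25.7, 73.7

(scatter of a reading: 0.3 percentage points)

- average number of monomer units in a chain (chains begun, living or dead) at 2.5 min
- part of the free monomer that has reacted at 2.5 min

- the average divides the monomer in chains by the number of chains begun, living and dead together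
- what was read earlier has a scatter of 0.3 percentage points, one standard deviation
- the earlier runs do not show the number of chains; that part of a forecast is a guess

I read the summer run by rows first. From 10.0 s to 20.0 s free monomer drops 9.5 percentage points. Over the next equal stretch, to 30.0 s, it drops 5.6 points, which is less. So in this flask the first fork, reacted or not, is slowing.

Then I read column against column. In the last row the two columns fall 0.6 points short of the charge, against a scatter of 0.3 points. So at the second fork a reacted unit reaches a chain with a chance of about 97.7%, as a reading.

The third fork is a guess, since the readings show no chain count: I let each initiator begin one chain. The charge ratio is then 250, free monomer charged per initiator charged. This ratio times the fraction in chains gives the average chain.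

The forecast says 40% reacted, within 34% to 54%, and dp 100, within 55 to 200. Its ground is that “conversion is heading toward a limit rather than toward completion”. On its 40%, my chance and ratio give 97.7, against its 100.

The flask gives dp 98.5 and c 41.7%.

    2 free monomer → homo dimer (k = 8.41 × 10⁻⁴ L mol⁻¹ s⁻¹)
    free monomer + initiator → living end + monomer in chains (k = 6.16 L mol⁻¹ s⁻¹)
    free monomer + living end → monomer in chains + living end, rate k3*[living end]*[free monomer] (k = 42.2 L mol⁻¹ s⁻¹)
    monomer in chains + living end → free monomer + living end, rate k4*[living end] as long as [monomer in chains] is above zero (k = 4.93 s⁻¹)

In this flask at 2.50 min, monomer in chains holds 39.4% and homo dimer 2.27%. Initiator has 0% of its charge left, less than the 58% of free monomer. The ratio 250 on that fraction in chains gives 98.5 units per chain.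

The neighbour with 0.0014 M of initiator has its ratio cut to 143. With this flask's fraction in chains, that gives 56.3. The neighbour itself gives dp 56.8, with c 41.8%.

(The readings stem from a simulated flask with constants of no real substance, and the scatter is random.)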